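## Structural features

Jezonodione is a bicyclo[3.2.1]oct-3-ene-2,8-dione. A cyclopentanone (ring A: C1, C8, C5, C6, C7) and a cyclohexenone (ring B: C1, C2, C3, C4, C5, C8) share the unit C1–C8–C5, so the C8 ketone is the one-carbon bridge. Four contiguous stereocentres run round ring A (C5, C6, C7, C1): the 3,5-dihydroxyphenyl group on C6 is exo, the 3,4-dihydroxyphenyl group on C7 is endo and trans to it, and both bridgeheads carry hydrogen. C4 bears an (E)-3,4-dihydroxystyryl group (styryl carbons C9 and C10), which extends the C2 enone into an electron-rich dienone. The fragile elements are the six phenols (two oxidisable catechols), the acid-sensitive styryl dienone, and the C2/C8 1,3-diketone, whose central carbon C1 is a bridgehead that cannot enolise, so the diketone is open to retro-Claisen cleavage by nucleophilic base. The real difficulty is the unsymmetrical decoration of ring A. The two α-carbons of the C8 ketone must be told apart (C1 next to the catechol-bearing C7, C5 next to the resorcinol-bearing C6), the trans array C5/C6/C7 must be set in absolute terms, and ring B must be bridged across the face on which the C7 aryl already sits. The key step uses the fact that C8 is bonded to C1, a carbon whose neighbour C7 carries an aryl group and a hydrogen: this is the imprint of a C5-bound aldehyde C8–H adding across a C1=C7 1,1-disubstituted alkene.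

## Logic of the disconnections

**26 to 25.** The six aryl O–H bonds are replaced by O–CH3. Free catechols would not survive divalent palladium, amide bases or boron Lewis acids, and methyl ethers are the protection in which all three aryl building blocks are sold. Nothing is gained in skeleton. The demand is a sixfold dealkylation that spares the dienone and the non-enolisable 1,3-diketone.

**25 to 23.** The C3=C4 π bond is removed (hydrogen added at C3 and C4). With C4 saturated the side chain is an ordinary acyl donor and C5–H is an ordinary ketone α-hydrogen, so the C1 enolate can be formed later; an unsaturated chain would make C5–H the most acidic site. The forward dehydrogenation must be regiospecific, which the bridgeheads guarantee: C3 is the only enolisable position of 23. It also needs H4 on the accessible face of the enol ether, so the C4 epimer with H4 on the face remote from the C6–C7 bridge is chosen deliberately, not left open.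

**23 to 20.** The bond C1–C2 is cut. It is the only ring B bond that a ketone enolate (C1) and a carboxyl-level carbon (C2) can make, and cutting it turns the bridged bicycle into a monocycle with one stereocentre fewer. The forward step needs deprotonation at C1 and not C5, and an acyl donor whose tetrahedral adduct lasts until the quench, because the product cannot protect itself as an enolate.

**20 to 19 (key).** The bond C1–C8 is cut and the hydrogen on C7 is returned to C8. The C8 ketone of 20 has a CH2 (C1) next to an aryl-bearing CH (C7), which is the hydroacylation retron. The cut gives a pent-4-enal whose C5 and C6 centres and C5 side chain are what a [3,3] shift delivers. Ring A and C7 disappear, and the two α-carbons of the ketone are differentiated by construction. The forward step must engage the C1=C7 alkene and not the C9=C10 alkene (which also lies four atoms from C8), deliver hydride to the C7 face that leaves the two aryl groups trans, and avoid decarbonylation and epimerisation at C5.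

**19 to 18 to 16.** Only the oxidation level of C8 changes. The [3,3] shift gives a carboxylic acid, and any hydride reagent that stops at the aldehyde would also reduce the amide. The acid is therefore taken to the alcohol with borohydride and re-oxidised; both steps must leave the amide and the two alkenes alone.

**16 to 14.** The bond C5–C6 is cut and O–C1 re-formed (retro-[3,3]). This sets C5 and C6 together, creates the C7=C1 alkene and brings C2–C4 in with the acid part. The demands are enolisation of the ester and not the amide, an enolate with C4 cis to the O–metal oxygen, a chair transition state, and enantioface control from a chiral ligand on boron, because the allylic carbon C1 is a CH2 and can carry no chirality.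

**14 to 13 to 12 + 5.** The amide C–N and ester C–O bonds are cut. 12 is prochiral, so opening it with 5 under a chiral catalyst joins the two halves and sets C4 at no cost in steps. The demand is differentiation of the two enantiotopic carbonyl groups.

**12 to 11 to 10 to 9 to 8 to 6 + 7.** The two bonds from C4 to the malonate carbons are cut (Knoevenagel, then Michael), with loss of two carboxyl carbons. The forward Michael step must be 1,4 and not 1,6, and the decarboxylation must avoid hot strong acid.

**5 to 4 to 3 to 1 + 2.** The C6=C7 double bond is cut (Perkin-type condensation) and the carboxyl group is reduced. The alkene geometry (aryl groups cis) must be secured here, because it decides the C5/C6 relationship in the [3,3] shift.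

## Other disconnections considered

**Alternative 1:** The cut is C5–C8, made while C8 is an O-allyl oxocarbenium carbon and not yet a ketone. In the forward sense the diallyl acetal-bearing cycloheptenone A1 is treated with Me3SiOTf and Et3N; its extended silyl dienol ether would attack through the γ-carbon C5 the oxocarbenium ion at C8 and give the bridged allyl ether A2.
- In favour: rings A and B close in one operation without a transition metal, and the dienone with its styryl group is already in place. On that point it is better than the chosen plan, which needs a late dehydrogenation.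
- Against: A1 is a seven-membered ring with three contiguous stereocentres (C1, C6, C7) that no single reliable reaction delivers. Deprotonation at C1 competes with γ-deprotonation at C5; it would erase the C1 centre and open β-elimination of allyl oxide from C8. A2 still needs deallylation and oxidation at C8.
- Comparison: structurally, the chosen plan builds ring A first with its α-carbons already differentiated, whereas this plan hides the same problem in A1. Mechanistically it is an ionisation and transannular C–C bond formation that must win over elimination, whereas the chosen route uses an organometallic C–H addition. The number of steps after the key step is about equal; the route to A1 is judged longer than the route to 19.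

**Alternative 2:** The cuts are C4–C5 and C1–C2. In the forward sense the regiodefined silyl enol ether A3 adds through C5 to the β-carbon of the N-dienoyl oxazolidinone A4 (TiCl4), and after LiN(SiMe3)2 the C1 enolate attacks the imide carbonyl to give the diketone A5.
- In favour: it is the most convergent plan, with two bonds and ring B formed in one pot. On convergence and probably on step count it is better than the chosen plan. A3 is regiodefined if made by conjugate arylation and enolate trapping, and that arylation can be made catalytic and asymmetric, which is better than a stoichiometric chiral boron reagent. The end game from A5 equals steps 12 and 13 of the chosen plan.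
- Against: the dienoyl imide can accept the nucleophile at the aryl-bearing terminus (1,6) as well as at C4. After the Michael step the most acidic site is the imide α-CH2 (C3), so base should form that enolate and not the C1 ketone enolate. The imide gives no stabilised tetrahedral adduct, so the expelled oxazolidinone anion can reopen the non-enolisable diketone. C4 is uncontrolled: A5 is the C4 epimer of 23.
- Comparison: both plans close ring B by the same C1–C2 acylation, so they are equal there. The chosen plan pays more steps to reach that point with one enolisable ketone site, a chelate-stabilised adduct and a defined C4.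

**Alternative 3:** Carbon C5 is excised, cutting C5–C8 and C5–C6. In the forward sense a diazoalkane one-carbon ring expansion of the dichlorocyclobutanone A6, with migration of the non-chlorinated aryl-bearing carbon C6, gives the dichlorocyclopentanone A7.
- In favour: it is the shortest entry to a trans-3,4-diarylcyclopentanone, and on step count to ring A it is better than the chosen plan. The trans relationship comes from alkene geometry in the ketene cycloaddition that leads to A6. The CCl2 group marks C1 against C5, which is equal in effect to the differentiation that the chosen plan obtains from the position of the aldehyde.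
- Against: nothing in the sequence controls absolute configuration, so a resolution would be needed. The cycloaddition must choose between two electron-rich aryl-bearing alkene carbons. A7 carries neither the C5 side chain nor C2–C4, so dechlorination and a Michael–Claisen sequence of the kind in Alternative 2 must follow, with the same weaknesses.
- Comparison: mechanistically it is a 1,2-shift with well-precedented regiochemistry and no catalyst to poison, against a catalytic C–H addition on a crowded substrate. Structurally it is a feeder for Alternative 2, not a complete plan, and its total step count is not expected to be lower.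

Key step: step 10

Remark on numbering: C1–C8 are the bicyclo[3.2.1]octane atoms of 26 throughout, and C9 and C10 are the styryl carbons attached to C4.

Remark on configuration: in the zigzag projection of the pentenal chain of 19 the C5 side chain and the C6 aryl are syn (threo); it is this relationship, not the anti one, that becomes 2,3-trans on the ring of 20.

Assumption: the hands of (DHQ)2AQN, of the (4S,5S)-bromoborane and of (R)-BINAP are assigned by analogy with simpler substrates; each reagent exists in the opposite hand (the quinidine-derived pseudoenantiomer, the (4R,5R)-borane, (S)-BINAP), which is substituted if a sense proves reversed.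

## Route

Step 1
Reactants: 1 2-(3,4-dimethoxyphenyl)acetic acid; 2 3,5-dimethoxybenzaldehyde
Product: 3 (2E)-2-(3,4-dimethoxyphenyl)-3-(3,5-dimethoxyphenyl)prop-2-enoic acid (aryl groups cis)
Conditions: Ac2O, Et3N, 110 °C; then H2O, aq. HCl, rt
Reagents that add atoms: none
Why: Perkin-type condensation of an arylacetic acid with an aromatic aldehyde; the E acid with the two aryl groups cis is the established outcome and fixes the alkene geometry that the later chair transition state needs.

Step 2
Reactants: 3 (2E)-2-(3,4-dimethoxyphenyl)-3-(3,5-dimethoxyphenyl)prop-2-enoic acid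
Product: 5 (2E)-2-(3,4-dimethoxyphenyl)-3-(3,5-dimethoxyphenyl)prop-2-en-1-ol (aryl groups cis), via ethoxycarbonyl mixed anhydride 4 (not isolated)
Conditions: ClCO2Et, Et3N, THF, 0 °C; then NaBH4, H2O, 0 °C to rt
Reagents that add atoms: none
Why: Activation as the mixed carbonic anhydride and borohydride reduction should give the primary allylic alcohol by 1,2-attack, as with cinnamic acids, without touching the trisubstituted alkene or its geometry.

Step 3
Reactants: 6 (2E)-3-(3,4-dimethoxyphenyl)prop-2-enal; 7 dimethyl propanedioate (two equivalents)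
Product: 9 tetramethyl 2-[(E)-2-(3,4-dimethoxyphenyl)ethenyl]propane-1,1,3,3-tetracarboxylate, via dienylidene malonate 8 (not isolated)
Conditions: piperidine, AcOH (cat.), toluene, reflux (Dean–Stark); then second equivalent of 7, NaOMe (cat.), MeOH, rt
Reagents that add atoms: none
Why: Knoevenagel condensation followed by Michael addition of a second malonate at the carbon next to the malonyl unit (1,4), the mode that keeps the styrene conjugation; no stereocentre arises because the two arms are identical.

Step 4
Reactants: 9 tetramethyl 2-[(E)-2-(3,4-dimethoxyphenyl)ethenyl]propane-1,1,3,3-tetracarboxylate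
Product: 11 3-[(E)-2-(3,4-dimethoxyphenyl)ethenyl]pentanedioic acid, via tetracarboxylic acid 10 (not isolated)
Conditions: LiOH, THF–H2O, 50 °C; aq. HCl to pH 2, 0 °C; then pyridine, 100 °C
Reagents that add atoms: lithium hydroxide, [Li+].[OH-]
Why: Saponification and thermal decarboxylation of the two malonic acid units (malonic ester synthesis); decarboxylation in pyridine avoids the hot mineral acid that could add a carboxyl group across the electron-rich styrene.

Step 5
Reactants: 11 3-[(E)-2-(3,4-dimethoxyphenyl)ethenyl]pentanedioic acid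
Product: 12 4-[(E)-2-(3,4-dimethoxyphenyl)ethenyl]oxane-2,6-dione
Conditions: Ac2O, 80 °C; evaporation with toluene
Reagents that add atoms: none
Why: Cyclodehydration of a glutaric acid to its six-membered anhydride; the product is prochiral, which the next step exploits.

Step 6
Reactants: 12 4-[(E)-2-(3,4-dimethoxyphenyl)ethenyl]oxane-2,6-dione; 5 (2E)-2-(3,4-dimethoxyphenyl)-3-(3,5-dimethoxyphenyl)prop-2-en-1-ol
Product: 14 (2E)-2-(3,4-dimethoxyphenyl)-3-(3,5-dimethoxyphenyl)prop-2-en-1-yl (3R)-3-[(E)-2-(3,4-dimethoxyphenyl)ethenyl]-5-[methoxy(methyl)amino]-5-oxopentanoate, via (3R)-hemiester acid 13 (not isolated)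
Conditions: (DHQ)2AQN (10 mol%), MTBE, −20 °C to rt; then MeNH(OMe)·HCl, EDC·HCl, HOBt, iPr2NEt, CH2Cl2, 0 °C to rt
Reagents that add atoms: N,O-dimethylhydroxylamine hydrochloride, CNOC.Cl
Why: Cinchona-alkaloid-catalysed desymmetrising alcoholysis of a 3-substituted glutaric anhydride differentiates the enantiotopic carbonyl groups and sets C4, and carbodiimide coupling of the freed acid installs the N-methoxy-N-methylamide; C4 is erased in step 12 but is set so that all later intermediates are single diastereomers and H4 ends on the open face of ring B.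

Step 7
Reactants: 14 (2E)-2-(3,4-dimethoxyphenyl)-3-(3,5-dimethoxyphenyl)prop-2-en-1-yl (3R)-3-[(E)-2-(3,4-dimethoxyphenyl)ethenyl]-5-[methoxy(methyl)amino]-5-oxopentanoate
Product: 16 (2S,3R)-4-(3,4-dimethoxyphenyl)-3-(3,5-dimethoxyphenyl)-2-{(1E,3S)-1-(3,4-dimethoxyphenyl)-5-[methoxy(methyl)amino]-5-oxopent-1-en-3-yl}pent-4-enoic acid, via boron ketene acetal 15 (not isolated)
Conditions: (4S,5S)-2-bromo-1,3-bis{[3,5-bis(trifluoromethyl)phenyl]sulfonyl}-4,5-diphenyl-1,3,2-diazaborolidine (2.2 equiv), iPr2NEt, CH2Cl2, −78 °C; then −20 °C to rt; H2O work-up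
Reagents that add atoms: none
Why: Ireland–Claisen rearrangement through a chiral boron enolate: soft enolisation of the ester (more acidic than the amide α-CH2) should give the enolate with C4 cis to the O–B oxygen, and a chair transition state with C4 and the C6 aryl both pseudo-equatorial gives the 2,3-syn acid. The C2-symmetric sulfonamide ligand on boron selects the enantioface pair and so sets C5 and C6, while the C7=C1 alkene is created.

Step 8
Reactants: 16 (2S,3R)-4-(3,4-dimethoxyphenyl)-3-(3,5-dimethoxyphenyl)-2-{(1E,3S)-1-(3,4-dimethoxyphenyl)-5-[methoxy(methyl)amino]-5-oxopent-1-en-3-yl}pent-4-enoic acid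
Product: 18 (3S,4E)-5-(3,4-dimethoxyphenyl)-3-[(2S,3R)-4-(3,4-dimethoxyphenyl)-3-(3,5-dimethoxyphenyl)-1-hydroxypent-4-en-2-yl]-N-methoxy-N-methylpent-4-enamide, via acyl imidazole 17 (not isolated)
Conditions: 1,1'-carbonyldiimidazole, THF, rt; then NaBH4, H2O, 0 °C
Reagents that add atoms: none
Why: Acyl imidazole formation and borohydride reduction to the primary alcohol; NaBH4 leaves the N-methoxy-N-methylamide and both alkenes untouched, which aluminium hydrides that stop at the aldehyde would not.

Step 9
Reactants: 18 (3S,4E)-5-(3,4-dimethoxyphenyl)-3-[(2S,3R)-4-(3,4-dimethoxyphenyl)-3-(3,5-dimethoxyphenyl)-1-hydroxypent-4-en-2-yl]-N-methoxy-N-methylpent-4-enamide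
Product: 19 (3S,4E)-5-(3,4-dimethoxyphenyl)-3-[(2S,3R)-4-(3,4-dimethoxyphenyl)-3-(3,5-dimethoxyphenyl)-1-oxopent-4-en-2-yl]-N-methoxy-N-methylpent-4-enamide
Conditions: DMP (1,1,1-triacetoxy-1,1-dihydro-1,2-benziodoxol-3(1H)-one), NaHCO3, CH2Cl2, 0 °C to rt
Reagents that add atoms: none
Why: Dess–Martin oxidation under buffered, non-basic conditions should give the α-branched aldehyde without epimerising C5; the aldehyde is used at once.

Step 10
Reactants: 19 (3S,4E)-5-(3,4-dimethoxyphenyl)-3-[(2S,3R)-4-(3,4-dimethoxyphenyl)-3-(3,5-dimethoxyphenyl)-1-oxopent-4-en-2-yl]-N-methoxy-N-methylpent-4-enamide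
Product: 20 (3S,4E)-5-(3,4-dimethoxyphenyl)-3-[(1S,2R,3S)-3-(3,4-dimethoxyphenyl)-2-(3,5-dimethoxyphenyl)-5-oxocyclopentyl]-N-methoxy-N-methylpent-4-enamide
Conditions: [Rh(nbd)2]BF4 (5 mol%), (R)-BINAP (5.5 mol%), H2 then Ar purge (catalyst activation), CH2Cl2, 25 °C
Reagents that add atoms: none
Why: The solvated cationic rhodium–BINAP complex (monovalent rhodium) inserts into the formyl C8–H bond, the C7=C1 alkene coordinates, hydride migrates to C7 so that rhodium sits on the terminal carbon C1, and C1–C8 reductive elimination from the six-membered acylrhodacycle releases the ketone. The closest known reaction type is the cationic rhodium–bisphosphine cyclisation of 4-substituted and 3,4-disubstituted pent-4-enals to 3- and 3,4-substituted cyclopentanones. Ring A is closed by reductive elimination from a six-membered metallacycle, which joins the acyl carbon to the distal alkene carbon (formally a 5-endo connection that a polar or radical path would disfavour). The new centre C7 is controlled by the chair-like rhodacycle, in which the C5 side chain, the C6 aryl and the C7 aryl all prefer pseudo-equatorial positions, so hydrogen arrives on the face that leaves the two aryl groups trans; the matched hand of BINAP reinforces this. The step needs chemoselectivity, because the C9=C10 styryl alkene also lies four atoms from C8 (through C4); substitution at the alkene terminus retards this cyclisation strongly, so the 1,1-disubstituted alkene should be engaged, and hydride insertion at the styryl alkene is reversible. Decarbonylation is limited by the fast intramolecular insertion at room temperature, and the neutral medium protects C5, whose 2,3-trans arrangement is in any case the stable one on the ring.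

Step 11
Reactants: 20 (3S,4E)-5-(3,4-dimethoxyphenyl)-3-[(1S,2R,3S)-3-(3,4-dimethoxyphenyl)-2-(3,5-dimethoxyphenyl)-5-oxocyclopentyl]-N-methoxy-N-methylpent-4-enamide
Product: 23 (1S,4S,5S,6R,7R)-7-(3,4-dimethoxyphenyl)-6-(3,5-dimethoxyphenyl)-4-[(E)-2-(3,4-dimethoxyphenyl)ethenyl]bicyclo[3.2.1]octane-2,8-dione, via lithium enolate 21 (not isolated), via tetrahedral lithium adduct 22 (not isolated)
Conditions: LiN(SiMe3)2 (1.3 equiv), THF, −78 to −20 °C; AcOH, −78 °C
Reagents that add atoms: none
Why: Intramolecular Claisen-type acylation: kinetic deprotonation at the unhindered C1 methylene and 6-(enolendo)-exo-trig attack on the amide carbonyl close ring B, and C1 is set because the chain on C5 can reach only the face cis to itself. The N-methoxy-N-methyl adduct should persist as a lithium chelate until the acid quench, so the non-enolisable 1,3-diketone is never exposed to the amide anion.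

Step 12
Reactants: 23 (1S,4S,5S,6R,7R)-7-(3,4-dimethoxyphenyl)-6-(3,5-dimethoxyphenyl)-4-[(E)-2-(3,4-dimethoxyphenyl)ethenyl]bicyclo[3.2.1]octane-2,8-dione
Product: 25 (1S,5R,6R,7R)-7-(3,4-dimethoxyphenyl)-6-(3,5-dimethoxyphenyl)-4-[(E)-2-(3,4-dimethoxyphenyl)ethenyl]bicyclo[3.2.1]oct-3-ene-2,8-dione, via trimethylsilyl enol ether 24 (not isolated)
Conditions: Me3SiOTf, Et3N, CH2Cl2, 0 °C; then Pd(OAc)2, MeCN, rt
Reagents that add atoms: none
Why: Saegusa–Ito dehydrogenation: C3 is the only enolisable position (C1 is a bridgehead and C8 has no enolisable α-hydrogen), so soft silylation is regiospecific. Pd(OAc)2 should bind the enol ether on the face remote from the C6–C7 bridge and its endo aryl, where the chosen C4 epimer presents H4 for syn β-hydride elimination; this creates the dienone and removes the C4 centre.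

Step 13
Reactants: 25 (1S,5R,6R,7R)-7-(3,4-dimethoxyphenyl)-6-(3,5-dimethoxyphenyl)-4-[(E)-2-(3,4-dimethoxyphenyl)ethenyl]bicyclo[3.2.1]oct-3-ene-2,8-dione
Product: 26 jezonodione, (1S,5R,6R,7R)-7-(3,4-dihydroxyphenyl)-6-(3,5-dihydroxyphenyl)-4-[(E)-2-(3,4-dihydroxyphenyl)ethenyl]bicyclo[3.2.1]oct-3-ene-2,8-dione
Conditions: BBr3, CH2Cl2, −78 to 0 °C; then MeOH, H2O, 0 °C (Ar)
Reagents that add atoms: none
Why: Lewis-acid cleavage of the six aryl methyl ethers (bromide attacks the methyl of the boron-complexed ether); low temperature and a non-basic quench should spare the dienone and the 1,3-diketone, and no stereocentre is touched.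

## Compound list

1 | 2-(3,4-dimethoxyphenyl)acetic acid | OC(=O)Cc1ccc(OC)c(OC)c1 | starting material
2 | 3,5-dimethoxybenzaldehyde | O=Cc1cc(OC)cc(OC)c1 | starting material
3 | (2E)-2-(3,4-dimethoxyphenyl)-3-(3,5-dimethoxyphenyl)prop-2-enoic acid | OC(=O)/C(c1ccc(OC)c(OC)c1)=C/c1cc(OC)cc(OC)c1 | intermediate
4 | ethyl carbonic mixed anhydride of 3 | CCOC(=O)OC(=O)/C(c1ccc(OC)c(OC)c1)=C/c1cc(OC)cc(OC)c1 | intermediate (not isolated)
5 | (2E)-2-(3,4-dimethoxyphenyl)-3-(3,5-dimethoxyphenyl)prop-2-en-1-ol | OC/C(c1ccc(OC)c(OC)c1)=C/c1cc(OC)cc(OC)c1 | intermediate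
6 | (2E)-3-(3,4-dimethoxyphenyl)prop-2-enal | O=C/C=C/c1ccc(OC)c(OC)c1 | starting material
7 | dimethyl propanedioate (dimethyl malonate) | COC(=O)CC(=O)OC | starting material
8 | dimethyl 2-[(2E)-3-(3,4-dimethoxyphenyl)prop-2-en-1-ylidene]propanedioate | COC(=O)C(C(=O)OC)=C/C=C/c1ccc(OC)c(OC)c1 | intermediate (not isolated)
9 | tetramethyl 2-[(E)-2-(3,4-dimethoxyphenyl)ethenyl]propane-1,1,3,3-tetracarboxylate | COC(=O)C(C(=O)OC)C(/C=C/c1ccc(OC)c(OC)c1)C(C(=O)OC)C(=O)OC | intermediate
10 | 2-[(E)-2-(3,4-dimethoxyphenyl)ethenyl]propane-1,1,3,3-tetracarboxylic acid | OC(=O)C(C(O)=O)C(/C=C/c1ccc(OC)c(OC)c1)C(C(O)=O)C(O)=O | intermediate (not isolated)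
11 | 3-[(E)-2-(3,4-dimethoxyphenyl)ethenyl]pentanedioic acid | OC(=O)CC(/C=C/c1ccc(OC)c(OC)c1)CC(O)=O | intermediate
12 | 4-[(E)-2-(3,4-dimethoxyphenyl)ethenyl]oxane-2,6-dione | O=C1CC(/C=C/c2ccc(OC)c(OC)c2)CC(=O)O1 | intermediate
13 | (3R)-5-{[(2E)-2-(3,4-dimethoxyphenyl)-3-(3,5-dimethoxyphenyl)prop-2-en-1-yl]oxy}-3-[(E)-2-(3,4-dimethoxyphenyl)ethenyl]-5-oxopentanoic acid | OC(=O)C[C@@H](/C=C/c1ccc(OC)c(OC)c1)CC(=O)OC/C(c1ccc(OC)c(OC)c1)=C/c1cc(OC)cc(OC)c1 | intermediate (not isolated)
14 | (2E)-2-(3,4-dimethoxyphenyl)-3-(3,5-dimethoxyphenyl)prop-2-en-1-yl (3R)-3-[(E)-2-(3,4-dimethoxyphenyl)ethenyl]-5-[methoxy(methyl)amino]-5-oxopentanoate | CON(C)C(=O)C[C@@H](/C=C/c1ccc(OC)c(OC)c1)CC(=O)OC/C(c1ccc(OC)c(OC)c1)=C/c1cc(OC)cc(OC)c1 | intermediate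
15 | boron ketene acetal of 14 (enolate carbon C5; C4 cis to the O–B oxygen; boron in the (4S,5S)-1,3-bis{[3,5-bis(trifluoromethyl)phenyl]sulfonyl}-4,5-diphenyl-1,3,2-diazaborolidine ring) | CON(C)C(=O)C[C@@H](/C=C/c1ccc(OC)c(OC)c1)/C=C(\OB1N(S(=O)(=O)c2cc(C(F)(F)F)cc(C(F)(F)F)c2)[C@@H](c2ccccc2)[C@H](c2ccccc2)N1S(=O)(=O)c1cc(C(F)(F)F)cc(C(F)(F)F)c1)OC/C(c1ccc(OC)c(OC)c1)=C/c1cc(OC)cc(OC)c1 | intermediate (not isolated)
16 | (2S,3R)-4-(3,4-dimethoxyphenyl)-3-(3,5-dimethoxyphenyl)-2-{(1E,3S)-1-(3,4-dimethoxyphenyl)-5-[methoxy(methyl)amino]-5-oxopent-1-en-3-yl}pent-4-enoic acid | OC(=O)[C@@H]([C@H](/C=C/c1ccc(OC)c(OC)c1)CC(=O)N(C)OC)[C@H](c1cc(OC)cc(OC)c1)C(=C)c1ccc(OC)c(OC)c1 | intermediate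
17 | 1H-imidazol-1-yl ketone (acyl imidazole) of 16 | O=C(n1ccnc1)[C@@H]([C@H](/C=C/c1ccc(OC)c(OC)c1)CC(=O)N(C)OC)[C@H](c1cc(OC)cc(OC)c1)C(=C)c1ccc(OC)c(OC)c1 | intermediate (not isolated)
18 | (3S,4E)-5-(3,4-dimethoxyphenyl)-3-[(2S,3R)-4-(3,4-dimethoxyphenyl)-3-(3,5-dimethoxyphenyl)-1-hydroxypent-4-en-2-yl]-N-methoxy-N-methylpent-4-enamide | OC[C@@H]([C@H](/C=C/c1ccc(OC)c(OC)c1)CC(=O)N(C)OC)[C@H](c1cc(OC)cc(OC)c1)C(=C)c1ccc(OC)c(OC)c1 | intermediate
19 | (3S,4E)-5-(3,4-dimethoxyphenyl)-3-[(2S,3R)-4-(3,4-dimethoxyphenyl)-3-(3,5-dimethoxyphenyl)-1-oxopent-4-en-2-yl]-N-methoxy-N-methylpent-4-enamide | O=C[C@@H]([C@H](/C=C/c1ccc(OC)c(OC)c1)CC(=O)N(C)OC)[C@H](c1cc(OC)cc(OC)c1)C(=C)c1ccc(OC)c(OC)c1 | intermediate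
20 | (3S,4E)-5-(3,4-dimethoxyphenyl)-3-[(1S,2R,3S)-3-(3,4-dimethoxyphenyl)-2-(3,5-dimethoxyphenyl)-5-oxocyclopentyl]-N-methoxy-N-methylpent-4-enamide | O=C1C[C@H](c2ccc(OC)c(OC)c2)[C@@H](c2cc(OC)cc(OC)c2)[C@@H]1[C@H](/C=C/c1ccc(OC)c(OC)c1)CC(=O)N(C)OC | intermediate
21 | lithium enolate of 20 toward C1 | [Li]OC1=C[C@H](c2ccc(OC)c(OC)c2)[C@@H](c2cc(OC)cc(OC)c2)[C@@H]1[C@H](/C=C/c1ccc(OC)c(OC)c1)CC(=O)N(C)OC | intermediate (not isolated)
22 | lithium alkoxide of the C2 N-methoxy-N-methyl hemiaminal of 23 (C2 configuration open) | [Li]OC1(N(C)OC)C[C@@H](/C=C/c2ccc(OC)c(OC)c2)[C@@H]2C(=O)[C@H]1[C@H](c1ccc(OC)c(OC)c1)[C@H]2c1cc(OC)cc(OC)c1 | intermediate (not isolated)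
23 | (1S,4S,5S,6R,7R)-7-(3,4-dimethoxyphenyl)-6-(3,5-dimethoxyphenyl)-4-[(E)-2-(3,4-dimethoxyphenyl)ethenyl]bicyclo[3.2.1]octane-2,8-dione | O=C1C[C@@H](/C=C/c2ccc(OC)c(OC)c2)[C@@H]2C(=O)[C@H]1[C@H](c1ccc(OC)c(OC)c1)[C@H]2c1cc(OC)cc(OC)c1 | intermediate
24 | 2-trimethylsilyloxy-bicyclo[3.2.1]oct-2-en-8-one derived from 23 (enol ether C2=C3) | C[Si](C)(C)OC1=C[C@@H](/C=C/c2ccc(OC)c(OC)c2)[C@@H]2C(=O)[C@H]1[C@H](c1ccc(OC)c(OC)c1)[C@H]2c1cc(OC)cc(OC)c1 | intermediate (not isolated)
25 | (1S,5R,6R,7R)-7-(3,4-dimethoxyphenyl)-6-(3,5-dimethoxyphenyl)-4-[(E)-2-(3,4-dimethoxyphenyl)ethenyl]bicyclo[3.2.1]oct-3-ene-2,8-dione | O=C1C=C(/C=C/c2ccc(OC)c(OC)c2)[C@@H]2C(=O)[C@H]1[C@H](c1ccc(OC)c(OC)c1)[C@H]2c1cc(OC)cc(OC)c1 | intermediate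
26 | jezonodione, (1S,5R,6R,7R)-7-(3,4-dihydroxyphenyl)-6-(3,5-dihydroxyphenyl)-4-[(E)-2-(3,4-dihydroxyphenyl)ethenyl]bicyclo[3.2.1]oct-3-ene-2,8-dione | O=C1C=C(/C=C/c2ccc(O)c(O)c2)[C@@H]2C(=O)[C@H]1[C@H](c1ccc(O)c(O)c1)[C@H]2c1cc(O)cc(O)c1 | target

## Step count and least certain steps

Total: 13 steps. Longest linear sequence: 11 steps (steps 3 to 13, from 6 and 7); the branch from 1 and 2 (steps 1 and 2) joins at step 6.

**Step 10 (key step).** Turnover may be slow on this crowded 2,3,4-trisubstituted pentenal, so that decarbonylation of the acylrhodium hydride, insertion of the C9=C10 styryl alkene, or hydride delivery to the wrong face of C7 competes. Coordination of the cationic metal by the electron-rich arenes may slow the catalyst further. The fallback forms the same C1–C8 bond by polar organometallic chemistry; it sets out from 16 and returns at 20.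
- 16 is converted with EtSH, EDC·HCl and DMAP into the S-ethyl thioester F1.
- 9-Borabicyclo[3.3.1]nonane should add only to the 1,1-disubstituted alkene, with boron on C1, to give the B-alkyl borane F2, which is used without isolation.
- Pd2(dba)3 with tri(2-furyl)phosphine, Cu(O2CC4H3S) and Cs2CO3 in THF then joins C1 to the thioester carbon in a Liebeskind–Srogl-type acylative coupling and gives 20.
- In this fallback C7 is set in the hydroboration under substrate control only, so the C7 epimers would have to be separated at 20.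

**Step 7.** Enantioface control may be insufficient for this β-branched enolate, the boron reagent may be held by the amide carbonyl, or the enolate may form with the other geometry and lead to the 2,3-anti acid. C5 alone would be correctable, by base equilibration of 20 to the stable 2,3-trans ring; C6 would not. The fallback replaces reagent control by separation of diastereomers, which the fixed C4 centre makes possible; it sets out from 14 and returns at 16.
- LiN(iPr)2 and Me3SiCl in THF–DMPU at −78 °C give the trimethylsilyl ketene acetal F3 (C4 cis to the O–Si oxygen).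
- F3 rearranges on warming to the trimethylsilyl ester F4.
- Hydrolysis gives 16 together with its (2R,3S) diastereomer F5. The two are separated by chromatography or by crystallisation of an amine salt, at the cost of about half the material.

**Step 11.** Closure may fail because C2 must approach C1 on the face that carries the C7 aryl; the enolate may then equilibrate toward C5, or the 1,3-diketone may be cleaved during the quench. The fallback closes the same bond by aldol addition and oxidation; it sets out from 20 and returns at 23.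
- The ketone is protected in the flask as its lithium enolate (LiN(SiMe3)2, −78 °C) while iBu2AlH reduces the N-methoxy-N-methylamide; work-up gives the keto aldehyde F6.
- 1,8-Diazabicyclo[5.4.0]undec-7-ene in dilute CH2Cl2 should effect the intramolecular aldol addition of C1 to the aldehyde and give the ketol F7.
- Dess–Martin oxidation of F7 gives 23.

**Step 13.** Bromide or HBr may add to the dienone, the electron-rich styryl dienone may cyclise under acid, or the diketone may cleave during the quench. The fallback moves the demethylation ahead of the dienone and changes the protecting group; it sets out from 23 and returns at 26.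
- BBr3 converts 23 into the hexaphenol F8.
- Ac2O and pyridine give the hexaacetate F9.
- Me3SiOTf and Et3N give the silyl enol ether F10 (not isolated), and Pd(OAc)2 gives jezonodione hexaacetate F11.
- HCl in MeOH (from AcCl) at 0 °C to rt removes the acetates under non-basic conditions and gives 26.

## Further compounds

F1 | step 10 | S-ethyl (2S,3R)-4-(3,4-dimethoxyphenyl)-3-(3,5-dimethoxyphenyl)-2-{(1E,3S)-1-(3,4-dimethoxyphenyl)-5-[methoxy(methyl)amino]-5-oxopent-1-en-3-yl}pent-4-enethioate | CCSC(=O)[C@@H]([C@H](/C=C/c1ccc(OC)c(OC)c1)CC(=O)N(C)OC)[C@H](c1cc(OC)cc(OC)c1)C(=C)c1ccc(OC)c(OC)c1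
F2 | step 10 | S-ethyl (2S,3R,4S)-5-(9-borabicyclo[3.3.1]nonan-9-yl)-4-(3,4-dimethoxyphenyl)-3-(3,5-dimethoxyphenyl)-2-{(1E,3S)-1-(3,4-dimethoxyphenyl)-5-[methoxy(methyl)amino]-5-oxopent-1-en-3-yl}pentanethioate | CCSC(=O)[C@@H]([C@H](/C=C/c1ccc(OC)c(OC)c1)CC(=O)N(C)OC)[C@H](c1cc(OC)cc(OC)c1)[C@@H](c1ccc(OC)c(OC)c1)CB1C2CCCC1CCC2
F3 | step 7 | trimethylsilyl ketene acetal of 14 (C4 cis to the O–Si oxygen) | CON(C)C(=O)C[C@@H](/C=C/c1ccc(OC)c(OC)c1)/C=C(\O[Si](C)(C)C)OC/C(c1ccc(OC)c(OC)c1)=C/c1cc(OC)cc(OC)c1
F4 | step 7 | trimethylsilyl ester of 16 | C[Si](C)(C)OC(=O)[C@@H]([C@H](/C=C/c1ccc(OC)c(OC)c1)CC(=O)N(C)OC)[C@H](c1cc(OC)cc(OC)c1)C(=C)c1ccc(OC)c(OC)c1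
F5 | step 7 | (2R,3S)-4-(3,4-dimethoxyphenyl)-3-(3,5-dimethoxyphenyl)-2-{(1E,3S)-1-(3,4-dimethoxyphenyl)-5-[methoxy(methyl)amino]-5-oxopent-1-en-3-yl}pent-4-enoic acid | OC(=O)[C@H]([C@H](/C=C/c1ccc(OC)c(OC)c1)CC(=O)N(C)OC)[C@@H](c1cc(OC)cc(OC)c1)C(=C)c1ccc(OC)c(OC)c1
F6 | step 11 | (3S,4E)-5-(3,4-dimethoxyphenyl)-3-[(1S,2R,3S)-3-(3,4-dimethoxyphenyl)-2-(3,5-dimethoxyphenyl)-5-oxocyclopentyl]pent-4-enal | O=C1C[C@H](c2ccc(OC)c(OC)c2)[C@@H](c2cc(OC)cc(OC)c2)[C@@H]1[C@H](/C=C/c1ccc(OC)c(OC)c1)CC=O
F7 | step 11 | (1S,4S,5S,6R,7R)-7-(3,4-dimethoxyphenyl)-6-(3,5-dimethoxyphenyl)-4-[(E)-2-(3,4-dimethoxyphenyl)ethenyl]-2-hydroxybicyclo[3.2.1]octan-8-one (C2 configuration open) | OC1C[C@@H](/C=C/c2ccc(OC)c(OC)c2)[C@@H]2C(=O)[C@H]1[C@H](c1ccc(OC)c(OC)c1)[C@H]2c1cc(OC)cc(OC)c1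
F8 | step 13 | (1S,4S,5S,6R,7R)-7-(3,4-dihydroxyphenyl)-6-(3,5-dihydroxyphenyl)-4-[(E)-2-(3,4-dihydroxyphenyl)ethenyl]bicyclo[3.2.1]octane-2,8-dione | O=C1C[C@@H](/C=C/c2ccc(O)c(O)c2)[C@@H]2C(=O)[C@H]1[C@H](c1ccc(O)c(O)c1)[C@H]2c1cc(O)cc(O)c1
F9 | step 13 | hexaacetate of F8 | O=C1C[C@@H](/C=C/c2ccc(OC(C)=O)c(OC(C)=O)c2)[C@@H]2C(=O)[C@H]1[C@H](c1ccc(OC(C)=O)c(OC(C)=O)c1)[C@H]2c1cc(OC(C)=O)cc(OC(C)=O)c1
F10 | step 13 | 2-trimethylsilyl enol ether (C2=C3) of F9 | C[Si](C)(C)OC1=C[C@@H](/C=C/c2ccc(OC(C)=O)c(OC(C)=O)c2)[C@@H]2C(=O)[C@H]1[C@H](c1ccc(OC(C)=O)c(OC(C)=O)c1)[C@H]2c1cc(OC(C)=O)cc(OC(C)=O)c1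
F11 | step 13 | jezonodione hexaacetate | O=C1C=C(/C=C/c2ccc(OC(C)=O)c(OC(C)=O)c2)[C@@H]2C(=O)[C@H]1[C@H](c1ccc(OC(C)=O)c(OC(C)=O)c1)[C@H]2c1cc(OC(C)=O)cc(OC(C)=O)c1
A1 | alternative 1 | 7-[bis(prop-2-en-1-yloxy)methyl]-6-(3,4-dimethoxyphenyl)-5-(3,5-dimethoxyphenyl)-3-[(E)-2-(3,4-dimethoxyphenyl)ethenyl]cyclohept-2-en-1-one (ring centres configured as C6, C7 and C1 of 26) | O=C1C=C(/C=C/c2ccc(OC)c(OC)c2)C[C@H](c2cc(OC)cc(OC)c2)[C@@H](c2ccc(OC)c(OC)c2)[C@@H]1C(OCC=C)OCC=C
A2 | alternative 1 | 8-deoxo-8-(prop-2-en-1-yloxy) hexa-O-methyl jezonodione (C8 epimer arbitrary) | O=C1C=C(/C=C/c2ccc(OC)c(OC)c2)[C@@H]2[C@H](OCC=C)[C@H]1[C@H](c1ccc(OC)c(OC)c1)[C@H]2c1cc(OC)cc(OC)c1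
A3 | alternative 2 | trans-4-(3,4-dimethoxyphenyl)-3-(3,5-dimethoxyphenyl)-1-(trimethylsilyloxy)cyclopent-1-ene | C[Si](C)(C)OC1=C[C@H](c2cc(OC)cc(OC)c2)[C@@H](c2ccc(OC)c(OC)c2)C1
A4 | alternative 2 | 3-[(2E,4E)-5-(3,4-dimethoxyphenyl)penta-2,4-dienoyl]-1,3-oxazolidin-2-one | O=C(/C=C/C=C/c1ccc(OC)c(OC)c1)N1CCOC1=O
A5 | alternative 2 | 3,4-dihydro hexa-O-methyl jezonodione (C4 epimer of 23) | O=C1C[C@H](/C=C/c2ccc(OC)c(OC)c2)[C@@H]2C(=O)[C@H]1[C@H](c1ccc(OC)c(OC)c1)[C@H]2c1cc(OC)cc(OC)c1
A6 | alternative 3 | trans-2,2-dichloro-3-(3,4-dimethoxyphenyl)-4-(3,5-dimethoxyphenyl)cyclobutan-1-one | O=C1[C@H](c2cc(OC)cc(OC)c2)[C@@H](c2ccc(OC)c(OC)c2)C1(Cl)Cl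
A7 | alternative 3 | trans-2,2-dichloro-3-(3,4-dimethoxyphenyl)-4-(3,5-dimethoxyphenyl)cyclopentan-1-one | O=C1C[C@H](c2cc(OC)cc(OC)c2)[C@@H](c2ccc(OC)c(OC)c2)C1(Cl)Cl
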